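## Structural features

Lasiodiplactone A (24) is a 12/6/6/5 tetracycle. A pentasubstituted benzene ring is fused on one edge to the 12-membered lactone of lasiodiplodin (aryl ester, seven CH2 groups, an O–CH(CH3) carbon of R configuration). On the opposite edge it is fused to a dihydropyran that shares a ketal carbon and a CH with a tetrahydrofuran. The benzene carbons are numbered here as in orsellinic acid: C-1 bears the lactone carbonyl, C-2 OMe, C-3 the only aromatic H, C-4 the pyran oxygen, C-5 the pyran CH2 and C-6 the macrocyclic chain. Three contiguous stereocentres sit on the tetrahydrofuran (methyl-bearing ketal carbon, ring-fusion CH, CH(CH3); all S). The ring fusion is cis, and the C-methyl group is trans to the benzylic CH2, on the convex face. The fourth centre is isolated in the macrolide. The mixed aryl/alkyl ketal is acid-labile, although it is also the thermodynamic resting form of the phenol/hydroxy ketone. The dialkoxyarene is open to electrophiles at C-3 and C-5, and benzylic derivatives at C-5 ionise easily. The macrolactone, a twisted 2,6-disubstituted benzoate, is unusually inert to nucleophiles. The real difficulty is not the macrolide but attaching a five-carbon unit regioselectively at C-5 with control of two adjacent carbon stereocentres. The key step exploits the fact that the five tetrahydrofuran atoms (ketal C, fusion CH, CH(CH3), OCH2, O) are those of a trans-α-benzyl-β-methyl-γ-butyrolactone. Its carbonyl carbon is the latent ketal carbon and its α-substituent is the pyran CH2, so a butenolide can take up methyl at the β-carbon and the C-5 benzylic carbon at the α-carbon in one operation.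

## Logic of the disconnections

**24 to 22 (through 23).** The aryl O–ketal C bond is cut and the phenol is capped as a benzyl ether. The cis-fused bicyclic ketal is the only geometrically reasonable outcome, so its configuration follows from the neighbouring CH. This removes one ring and one stereocentre. The forward step needs only a clean hydrogenolysis and mild acid. 22 must therefore contain nothing reducible apart from the benzyl ether.

**22 to 21.** The ketal C–CH3 bond is cut, which returns the lactol to a γ-lactone. The carbonyl of 21 is the natural place to bring in the last carbon. The demand is a single addition of MeLi to the lactone of 21 without touching the macrolactone. The hindrance of the aryl ester and a cold quench should secure this.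

**21 to 18 + 19 (through 20).** Two bonds on the lactone are cut: CH–CH3 at the β-carbon and CH–CH2Ar at the α-carbon. This splits the molecule into the whole macrolide (18), a four-carbon butenolide (19) and a methyl nucleophile, and removes both carbon stereocentres at once. The forward step must set the β-centre by catalyst control and the α-centre anti to it. No free MeMgBr may remain when 18 is added.

**18 to 17 to 16 to 14.** The C–Br bond is traced to an alcohol and an aldehyde, and the aryl C-5–C bond is cut. The one-carbon unit is introduced on the dialkyl ether 14 and not on a free 4-phenol. With a free phenol both ortho carbons (C-3 and C-5) are open to chelation-directed attack. In 14, C-3 lies between two alkoxy groups and is shielded, whereas C-5 is para to OMe. A design that formylates the free phenolic macrolide and benzylates afterwards was therefore set aside. Keeping the benzyl ether from the first step also saves a deprotection/reprotection pair. The demand is that the ester-deactivated ring is still nucleophilic enough for a Vilsmeier reagent.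

**14 to 13 to 12.** A ring C–C bond in the middle of the chain is cut after formal dehydrogenation (ring-closing metathesis). The macrocycle is thereby reduced to an open diene ester with two unhindered terminal alkenes. The demands are high dilution and an alkene reduction that leaves the aryl benzyl ether intact.

**12 to 7 + 10, and 10 to 8 + 9.** The acyl C–O bond is cut, giving a benzoic acid and a chiral alkenol. The alkenol is cut at the C-3–C-4 bond into an epoxide and a Grignard reagent. The stereocentre is bought and never reacts at carbon. The demand is acylation of a secondary alcohol by a hindered acid.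

**7 to 6 to 3 + 4 (through 5), and 3 to 2 to 1.** The benzylic C–C bond of the butenyl arm is cut (lateral alkylation of the ortho-toluate), then the two O-alkyl bonds. The chelated 2-OH and the free 4-OH of 1 differ enough in acidity to be alkylated in turn. The demands are low temperature to avoid self-condensation of 5 and a forcing hydrolysis of the hindered ester 6.

## Other disconnections considered

**Alternative 1:** The cut is made at the aryl C-4–O bond and the ketal C–OCH2 bond. The precursor is the tertiary indanyl hydroperoxide A1, in which the future ketal carbon is still bonded directly to the arene. Acid (TsOH) would ionise the O–O bond while the aryl carbon shifts from carbon to oxygen. This expands the indane to an O-aryl oxocarbenium ion, which the pendant CH2OH captures to give the tricyclic ketal A2.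
- In its favour: one cascade forms the aryl C–O bond and both heterocycles with no phenol protecting group. On rings formed per step this is better than the chosen key step, which closes none. The ketal configuration is fixed by cis fusion, as in the chosen plan.
- Against it here: the migrating aryl carbon has its methoxy group meta, so the shift is not accelerated and migration of the secondary ring carbon or of methyl can compete. A1 needs a ring stereocentre next to an exocyclic one, which is harder to set than a trans alkylation on a five-membered enolate. A tertiary hydroperoxide must also be made and handled.
- A2 still lacks the carboxyl carbon. C-1 must then be carboxylated between OMe and the chain, and a 12-membered lactone of a di-ortho-substituted acid must be closed in the presence of the acid-sensitive ketal.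
- Comparison: the chosen plan builds the macrolide first by robust chemistry. Alternative 1 pushes it to the most delicate stage and is unlikely to be shorter.

**Alternative 2:** The cut is made at the ester C–O bond and at one bond of the benzene ring, so arene and macrocycle both come from the open-chain diketo dioxinone carbinol A3. Heating would unmask an acylketene by retro-[4+2] loss of the ketone that masks the dioxinone. The remote secondary alcohol would trap it to give a 16-membered triketo lactone. Transannular aldol condensation would then aromatise to de-O-methyllasiodiplodin A4.
- In its favour: the benzene ring and the 12-membered lactone form in one metal-free operation, with retention at the carbinol carbon. No hindered ester is hydrolysed and no hindered acid is acylated. On these points it is better than steps 1 to 8 of the chosen plan.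
- Against it here: A3 is a sensitive polycarbonyl compound that needs several steps of its own. A4 has two free phenols that must be differentiated (4-O-benzylation and 2-O-methylation lead to 14). A4 contains none of the five tetrahydrofuran atoms.
- Comparison: this alternative replaces the route to 14 and not the key step. C-5 functionalisation and the butenolide coupling would still be needed. As a way to 14 it is about equal in step count and higher in risk, and it leaves the main difficulty untouched.

**Alternative 3:** The cut goes through the benzene ring itself. The 13-membered diazo keto lactone A5 would lose N2 on irradiation and contract by Wolff rearrangement to a 12-membered ring bearing an ester-substituted vinylketene. [2+2] addition of methoxyacetylene A7, four-electron ring opening and 6π electrocyclisation would then give the pentasubstituted phenol A6.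
- In its favour: the substitution pattern of the arene is fixed by connectivity and not by the regiochemistry of an electrophilic substitution. On this point it is better than step 9 of the chosen plan. The phenol arrives unprotected next to a preformed methyl ketal, so one acid-catalysed ketal exchange would complete the target. That is shorter after the key step than the two steps used here.
- Against it here: all the complexity is moved into A5, a macrocyclic 2-diazo-1,3-dicarbonyl compound. It needs an exocyclic trisubstituted alkene and already carries the stereodefined side chain, whose two stereocentres would have to be made by much the same chemistry as in the chosen plan. A7 is volatile and unstable. The cascade must run through four pericyclic or photochemical events on a precious late intermediate.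
- Comparison: it is mechanistically the most ambitious and regiochemically the cleanest. In step count and in reliance on well-behaved intermediates it is clearly inferior to the chosen plan.

Key step: step 12

Remark on the structures: atom-by-atom comparison shows that 18 and 21 carry the substitution pattern and the (R)-carbinol of 24, and that the (3S,4S)-trans lactone of 21 maps onto the S,S carbon centres of the tetrahydrofuran. No structure needed correction; only the way to 18 was redesigned.

Assumption: the (R,SP) antipode of the ferrocenyl diphosphine named in step 12 is taken to send methyl to the Si face of C-4 of 19 (this gives the S centre). If induction has the opposite sense, the mirror-image ligand is used and nothing else changes.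

## Route

Step 1
Reactants: 1 methyl orsellinate (methyl 2,4-dihydroxy-6-methylbenzoate)
Product: 2 methyl 4-(benzyloxy)-2-hydroxy-6-methylbenzoate
Conditions: BnBr (1.05 equiv), K2CO3, acetone, reflux
Reagents that add atoms: benzyl bromide, BrCc1ccccc1
Why: Williamson etherification; the 2-OH is tied up in a hydrogen bond to the ester carbonyl and is far less acidic and nucleophilic than the 4-OH, so monobenzylation should take place at O-4.

Step 2
Reactants: 2 methyl 4-(benzyloxy)-2-hydroxy-6-methylbenzoate
Product: 3 methyl 4-(benzyloxy)-2-methoxy-6-methylbenzoate
Conditions: MeI, K2CO3, DMF, 40 °C
Reagents that add atoms: iodomethane, CI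
Why: Williamson methylation of the remaining chelated phenol, which needs the more forcing dipolar aprotic conditions; nothing else in 2 is alkylated.

Step 3
Reactants: 3 methyl 4-(benzyloxy)-2-methoxy-6-methylbenzoate; 4 allyl bromide
Product: 6 methyl 4-(benzyloxy)-2-(but-3-en-1-yl)-6-methoxybenzoate, via lithiated toluate 5 (not isolated)
Conditions: LiN(iPr)2 (1.1 equiv), THF, −78 °C (3 added to the base); then 4, −78 °C → −20 °C
Reagents that add atoms: none
Why: Lateral lithiation of an ortho-toluate (the benzylic anion is conjugated with the ester) followed by SN2 allylation; low temperature, inverse addition and a reactive electrophile suppress self-condensation, and the benzyl ether CH2 is not acidic enough to compete.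

Step 4
Reactants: 6 methyl 4-(benzyloxy)-2-(but-3-en-1-yl)-6-methoxybenzoate
Product: 7 4-(benzyloxy)-2-(but-3-en-1-yl)-6-methoxybenzoic acid
Conditions: KOH, DMSO/H2O, 80 °C; then aq. HCl to pH 3, 0 °C
Reagents that add atoms: potassium hydroxide, [K+].[OH-]
Why: Saponification of a hindered 2,6-disubstituted benzoate, which needs hot hydroxide in a dipolar solvent; the ethers and the isolated terminal alkene are inert, and cold, mild acidification avoids protodecarboxylation of the electron-rich acid.

Step 5
Reactants: 8 (R)-propylene oxide; 9 but-3-en-1-ylmagnesium bromide
Product: 10 (R)-hept-6-en-2-ol
Conditions: CuI (10 mol%), THF, −30 °C → 0 °C; then aq. NH4Cl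
Reagents that add atoms: none
Why: Copper-catalysed SN2 opening of a terminal epoxide by a Grignard reagent at the CH2 terminus; the stereocentre is not involved, so the R configuration is carried over unchanged.

Step 6
Reactants: 7 4-(benzyloxy)-2-(but-3-en-1-yl)-6-methoxybenzoic acid; 10 (R)-hept-6-en-2-ol
Product: 12 (R)-hept-6-en-2-yl 4-(benzyloxy)-2-(but-3-en-1-yl)-6-methoxybenzoate, via aroyl chloride 11 (not isolated)
Conditions: (COCl)2, DMF (cat.), CH2Cl2, 0 °C → rt; evaporate; then 10, Et3N, DMAP, CH2Cl2, rt → 40 °C
Reagents that add atoms: none
Why: Esterification through the acid chloride with nucleophilic (DMAP) catalysis; electron-rich di-ortho-substituted aroyl chlorides react through an acylium-like pathway, and because the carbinol C–O bond is never broken the R configuration is retained.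

Step 7
Reactants: 12 (R)-hept-6-en-2-yl 4-(benzyloxy)-2-(but-3-en-1-yl)-6-methoxybenzoate
Product: 13 O-benzyl-didehydrolasiodiplodin, the (R)-configured 12-membered benzolactone with the ring C=C between the fourth and fifth chain carbons counted from the carbinol carbon (E/Z mixture)
Conditions: second-generation Grubbs catalyst RuCl2(=CHPh)(PCy3)(H2IMes) (5 mol%), CH2Cl2 (2 mM), reflux
Reagents that add atoms: none
Why: Ring-closing olefin metathesis of two unhindered terminal alkenes at high dilution, driven by loss of ethene; the arene and the ester hold the chain ends close, and the alkene geometry is irrelevant because the next step saturates it.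

Step 8
Reactants: 13 O-benzyl-didehydrolasiodiplodin (E/Z mixture)
Product: 14 O-benzyl-lasiodiplodin, the saturated (R)-configured 12-membered benzolactone with OMe at C-2 and OBn at C-4
Conditions: H2 (1 atm), RhCl(PPh3)3 (5 mol%), toluene/EtOH, rt
Reagents that add atoms: none
Why: Homogeneous hydrogenation with RhCl(PPh3)3 saturates the disubstituted ring alkene but does not hydrogenolyse aryl benzyl ethers, so the phenol protecting group is kept for the key step.

Step 9
Reactants: 14 O-benzyl-lasiodiplodin
Product: 16 5-formyl-O-benzyl-lasiodiplodin (CHO on the ring carbon between OBn and the macrocyclic CH2), via aryl iminium chloride 15 (not isolated)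
Conditions: POCl3, DMF, 0 °C → 70 °C; then ice/H2O
Reagents that add atoms: N,N-dimethylformamide, CN(C)C=O; water, O
Why: Vilsmeier–Haack formylation; in 1,3-dialkoxy-5-alkylbenzenes the chloroiminium ion attacks para to one alkoxy group and ortho to the other (C-5) and not the carbon flanked by two alkoxy groups (C-3), and the twisted ester deactivates only inductively; benzyl ether and lactone tolerate the conditions.

Step 10
Reactants: 16 5-formyl-O-benzyl-lasiodiplodin
Product: 17 5-(hydroxymethyl)-O-benzyl-lasiodiplodin
Conditions: NaBH4, MeOH/THF, 0 °C
Reagents that add atoms: none
Why: Chemoselective borohydride reduction of the aryl aldehyde; the hindered macrolactone is not reduced by NaBH4 at 0 °C.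

Step 11
Reactants: 17 5-(hydroxymethyl)-O-benzyl-lasiodiplodin
Product: 18 5-(bromomethyl)-O-benzyl-lasiodiplodin
Conditions: PBr3 (0.4 equiv), Et2O, 0 °C; cold aq. NaHCO3 wash; used crude at once
Reagents that add atoms: phosphorus tribromide, BrP(Br)Br
Why: Conversion of a benzylic alcohol into the bromide through its phosphite ester and displacement by bromide; the para-methoxy/ortho-benzyloxy benzylic bromide is expected to be labile, so it is not chromatographed and goes straight into step 12.

Step 12
Reactants: 19 furan-2(5H)-one; 18 5-(bromomethyl)-O-benzyl-lasiodiplodin
Product: 21 5-{[(3S,4S)-4-methyl-2-oxotetrahydrofuran-3-yl]methyl}-O-benzyl-lasiodiplodin (trans lactone), via magnesium enolate 20 (not isolated)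
Conditions: 19 (3.0 equiv), CuBr·SMe2 (5 mol%), (R)-1-[(SP)-2-(diphenylphosphino)ferrocenyl]ethyldicyclohexylphosphine (6 mol%), tBuOMe, −78 °C; MeMgBr (2.7 equiv, slow addition); then 18 (1.0 equiv) in THF/DMPU, −78 °C → 0 °C; aq. NH4Cl
Reagents that add atoms: methylmagnesium bromide, C[Mg]Br
Why: A methylcopper species carrying the chiral diphosphine binds the C=C of 19, transfers methyl to the β-carbon (C-4) through a trivalent copper σ-intermediate and reductive elimination, and transmetalation with MeMgBr releases the bromomagnesium enolate 20, which then displaces bromide from 18 in an SN2 reaction at its α-carbon. The closest known reaction type is the copper-catalysed enantioselective conjugate addition of Grignard reagents to unsaturated lactones with trapping of the magnesium enolate by a carbon electrophile. No ring is closed; two C–C bonds and two stereocentres are made, and the lactone carbonyl is kept as the future ketal carbon. The CH(CH3) centre is controlled by the ligand on copper, which should direct methyl to the Si face of C-4 and give the S configuration; the α-centre is controlled by the substrate, since the electrophile approaches the flat five-membered enolate anti to the neighbouring methyl group, giving the trans (3S,4S) lactone. Three selectivities are needed: no free MeMgBr may meet 18 (copper would cross-couple them), which the excess of 19 over the Grignard reagent secures; the macrolactone must survive, which its twisted 2,6-disubstituted aryl ester secures; and C-alkylation must win over O-alkylation, which the soft, highly SN2-active benzylic bromide favours. THF/DMPU is added with 18 to raise the nucleophilicity of the magnesium enolate, and the excess of enolate over 18 limits proton exchange with the product and hence dialkylation.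

Step 13
Reactants: 21 5-{[(3S,4S)-4-methyl-2-oxotetrahydrofuran-3-yl]methyl}-O-benzyl-lasiodiplodin
Product: 22 5-{[(3S,4S)-2-hydroxy-2,4-dimethyltetrahydrofuran-3-yl]methyl}-O-benzyl-lasiodiplodin (methyl lactol, anomeric mixture in equilibrium with the open hydroxy ketone)
Conditions: MeLi (1.2 equiv), THF, −78 °C; AcOH quench at −78 °C
Reagents that add atoms: methyllithium, [Li]C
Why: Nucleophilic addition of MeLi to the γ-lactone gives a lithium hemiketal alkoxide that persists at −78 °C and is protonated cold, so no ketone is exposed to the reagent and a second addition is avoided; the di-ortho-substituted aryl macrolactone is far less electrophilic, and the trans arrangement at the α-carbon is also the thermodynamically preferred one.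

Step 14
Reactants: 22 5-{[(3S,4S)-2-hydroxy-2,4-dimethyltetrahydrofuran-3-yl]methyl}-O-benzyl-lasiodiplodin
Product: 24 lasiodiplactone A, via phenolic lactol 23 (not isolated)
Conditions: H2 (1 atm), Pd/C (10% Pd on carbon), EtOAc, rt; filter; then CSA (10 mol%), 4 Å MS, CH2Cl2, rt
Reagents that add atoms: none
Why: Hydrogenolysis of the aryl benzyl ether frees the C-4 phenol, and acid then ionises the lactol to a cyclic oxocarbenium ion that the phenol captures in a six-membered ring closure (acid-catalysed ketalisation under thermodynamic control); since only the cis-fused furo[2,3-b]chroman is reasonable, the ketal carbon is set S by the adjacent S centre, and the other three centres are not touched.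

## Compound list

1 | methyl orsellinate | COC(=O)c1c(C)cc(O)cc1O | starting material
2 | methyl 4-(benzyloxy)-2-hydroxy-6-methylbenzoate | COC(=O)c1c(C)cc(OCc2ccccc2)cc1O | intermediate
3 | methyl 4-(benzyloxy)-2-methoxy-6-methylbenzoate | COC(=O)c1c(C)cc(OCc2ccccc2)cc1OC | intermediate
4 | allyl bromide | C=CCBr | starting material
5 | lithiated toluate (benzylic lithium derivative of 3) | COC(=O)c1c(C[Li])cc(OCc2ccccc2)cc1OC | intermediate (not isolated)
6 | methyl 4-(benzyloxy)-2-(but-3-en-1-yl)-6-methoxybenzoate | COC(=O)c1c(CCC=C)cc(OCc2ccccc2)cc1OC | intermediate
7 | 4-(benzyloxy)-2-(but-3-en-1-yl)-6-methoxybenzoic acid | OC(=O)c1c(CCC=C)cc(OCc2ccccc2)cc1OC | intermediate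
8 | (R)-propylene oxide | C[C@@H]1CO1 | starting material
9 | but-3-en-1-ylmagnesium bromide | C=CCC[Mg]Br | starting material
10 | (R)-hept-6-en-2-ol | C[C@@H](O)CCCC=C | intermediate
11 | 4-(benzyloxy)-2-(but-3-en-1-yl)-6-methoxybenzoyl chloride | ClC(=O)c1c(CCC=C)cc(OCc2ccccc2)cc1OC | intermediate (not isolated)
12 | (R)-hept-6-en-2-yl 4-(benzyloxy)-2-(but-3-en-1-yl)-6-methoxybenzoate | COc1cc(OCc2ccccc2)cc(CCC=C)c1C(=O)O[C@H](C)CCCC=C | intermediate
13 | O-benzyl-didehydrolasiodiplodin (E/Z mixture) | COc1cc(OCc2ccccc2)cc2c1C(=O)O[C@H](C)CCCC=CCC2 | intermediate
14 | O-benzyl-lasiodiplodin | COc1cc(OCc2ccccc2)cc2c1C(=O)O[C@H](C)CCCCCCC2 | intermediate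
15 | aryl iminium chloride (Vilsmeier adduct of 14 at C-5) | COc1cc(OCc2ccccc2)c(C=[N+](C)C)c2c1C(=O)O[C@H](C)CCCCCCC2.[Cl-] | intermediate (not isolated)
16 | 5-formyl-O-benzyl-lasiodiplodin | COc1cc(OCc2ccccc2)c(C=O)c2c1C(=O)O[C@H](C)CCCCCCC2 | intermediate
17 | 5-(hydroxymethyl)-O-benzyl-lasiodiplodin | COc1cc(OCc2ccccc2)c(CO)c2c1C(=O)O[C@H](C)CCCCCCC2 | intermediate
18 | 5-(bromomethyl)-O-benzyl-lasiodiplodin | COc1cc(OCc2ccccc2)c(CBr)c2c1C(=O)O[C@H](C)CCCCCCC2 | intermediate
19 | furan-2(5H)-one | O=C1C=CCO1 | starting material
20 | bromomagnesium enolate of (S)-4-methyldihydrofuran-2(3H)-one | C[C@@H]1COC(O[Mg]Br)=C1 | intermediate (not isolated)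
21 | 5-{[(3S,4S)-4-methyl-2-oxotetrahydrofuran-3-yl]methyl}-O-benzyl-lasiodiplodin | COc1cc(OCc2ccccc2)c(C[C@H]2[C@H](C)COC2=O)c2c1C(=O)O[C@H](C)CCCCCCC2 | intermediate
22 | 5-{[(3S,4S)-2-hydroxy-2,4-dimethyltetrahydrofuran-3-yl]methyl}-O-benzyl-lasiodiplodin | COc1cc(OCc2ccccc2)c(C[C@H]2[C@H](C)COC2(C)O)c2c1C(=O)O[C@H](C)CCCCCCC2 | intermediate
23 | 5-{[(3S,4S)-2-hydroxy-2,4-dimethyltetrahydrofuran-3-yl]methyl}lasiodiplodin (phenolic lactol) | COc1cc(O)c(C[C@H]2[C@H](C)COC2(C)O)c2c1C(=O)O[C@H](C)CCCCCCC2 | intermediate (not isolated)
24 | lasiodiplactone A | COc1cc2c(c3c1C(=O)O[C@H](C)CCCCCCC3)C[C@H]1[C@H](C)CO[C@@]1(C)O2 | target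

## Step count and least certain steps

Total: 14 steps. Longest linear sequence: 13 steps (steps 1 to 4 and 6 to 14, from 1 to 24); step 5 is a one-step branch from 8 and 9.

**Step 12 (key step).** The most likely failure is slow alkylation of the magnesium enolate by the di-ortho-substituted bromide, so that proton transfer, dialkylation or decomposition of the labile bromide takes over. Erosion of the enantioselectivity of the methyl transfer in the presence of the additives is a second risk.
Fallback, from 19 and 18 to 21: the copper-catalysed methyl addition to 19 is run alone and quenched to give (S)-4-methyldihydrofuran-2(3H)-one F1, whose enantiomeric purity can be secured at that stage. F1 is deprotonated with LiN(SiMe3)2 in THF at −78 °C, and the lithium enolate is alkylated with 18 in THF/DMPU, again anti to the methyl group, which returns to 21.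

**Step 9.** The ester-deactivated ring may react too slowly with the weak chloroiminium electrophile. Prolonged heating could then lead to partial loss of the benzyl ether or to some attack at C-3.
Fallback, from 14 to 16: bromination with NBS in MeCN (a smaller, more reactive electrophile, para to OMe) should give 5-bromo-O-benzyl-lasiodiplodin F2. Bromine–lithium exchange with n-BuLi in THF at −90 °C and a DMF quench returns to 16. The hindered lactone should survive the short-lived aryllithium.

**Step 13.** Collapse of the tetrahedral intermediate before the quench would lead to a second methyl addition. Enolisation of the lactone by MeLi would lead to recovered or epimerised material.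
Fallback, from 21 to 22: the lactone is opened with Me(MeO)NH·HCl/AlMe3 in CH2Cl2 at 0 °C to the hydroxy Weinreb amide F3. F3 is treated without delay with excess MeMgBr in THF at 0 °C. The chelated adduct cannot add twice, and work-up gives the hydroxy ketone, which closes to 22.

**Step 11.** Ionisation of the very electron-rich benzylic bromide during work-up or storage would cause hydrolysis back to 17 or self-alkylation of the arene.
Fallback, from 16 to 21 (steps 10 to 12 are bypassed): enolate 20 is generated as in step 12 and trapped with aldehyde 16 in an aldol addition, for which magnesium enolates are well suited. This gives the β-hydroxy lactone F4 as a mixture at the carbinol carbon. Ionic deoxygenation with Et3SiH/TFA in CH2Cl2 at −20 °C, through the stabilised benzylic cation, returns to 21.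

**Step 6.** Acylation of the secondary alcohol by the di-ortho-substituted aroyl chloride may be sluggish, so that hydrolysis of 11 on work-up returns 7.
Fallback, from 7 to 12: (S)-propylene oxide F5 is opened with 9 as in step 5 to give (S)-hept-6-en-2-ol F6. Mitsunobu esterification of 7 with F6 (PPh3, DIAD, toluene, 0 °C → rt) forms the ester by SN2 attack of the carboxylate at the carbinol carbon, with inversion to the R ester 12.

## Further compounds

F1 | step 12 | (S)-4-methyldihydrofuran-2(3H)-one | C[C@@H]1COC(=O)C1
F2 | step 9 | 5-bromo-O-benzyl-lasiodiplodin | COc1cc(OCc2ccccc2)c(Br)c2c1C(=O)O[C@H](C)CCCCCCC2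
F3 | step 13 | hydroxy Weinreb amide from 21 | COc1cc(OCc2ccccc2)c(C[C@@H]([C@H](C)CO)C(=O)N(C)OC)c2c1C(=O)O[C@H](C)CCCCCCC2
F4 | step 11 | β-hydroxy lactone (aldol adduct of 20 and 16) | COc1cc(OCc2ccccc2)c(C(O)[C@H]2[C@H](C)COC2=O)c2c1C(=O)O[C@H](C)CCCCCCC2
F5 | step 6 | (S)-propylene oxide | C[C@H]1CO1
F6 | step 6 | (S)-hept-6-en-2-ol | C[C@H](O)CCCC=C
A1 | alternative 1 | tertiary indanyl hydroperoxide | COc1cc2c(c(CCCCCCC[C@@H](C)O)c1)C[C@@H]([C@H](C)CO)C2(C)OO
A2 | alternative 1 | tricyclic ketal lacking the lactone carbonyl carbon | COc1cc2c(c(CCCCCCC[C@@H](C)O)c1)C[C@H]1[C@H](C)CO[C@@]1(C)O2
A3 | alternative 2 | diketo dioxinone carbinol | CC1(C)OC(=O)C=C(CC(=O)CC(=O)CCCCCCC[C@@H](C)O)O1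
A4 | alternative 2 | de-O-methyllasiodiplodin | Oc1cc(O)cc2c1C(=O)O[C@H](C)CCCCCCC2
A5 | alternative 3 | 13-membered diazo keto lactone | O=C1O[C@H](C)CCCCCCCC(=CC[C@H]2[C@H](C)COC2(C)OC)C(=O)C1=[N+]=[N-]
A6 | alternative 3 | phenolic 12-membered macrolide with the methyl-ketal side chain | COc1cc(O)c(C[C@H]2[C@H](C)COC2(C)OC)c2c1C(=O)O[C@H](C)CCCCCCC2
A7 | alternative 3 | methoxyacetylene | COC#C
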